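**Retrosynthetic overview**
- Target ⇐ DDQ dehydrogenation of the p-hydroxybenzylic alcohol of a 1-aryl-2-aryloxypropane-1,3-diol (passing through a dearomatised quinone methide tautomer). The carbinol centre is destroyed, so only C2 (R) has to be controlled.
- That tetraol ⇐ C(aryl)–C1 bond formation: an (R)-2-aryloxy-3-acetoxypropanal plus lithiated 4-bromo-2,6-dimethoxyphenol.
- The aldehyde ⇐ the (S)-monoester of a prochiral 2-aryloxypropane-1,3-diol. Key step: lipase acylation of one of its two enantiotopic CH2OH groups sets the only stereocentre.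
- The prochiral triol ⇐ eugenol + diethyl chloromalonate (SN2 ether formation, then hydroboration and ester reduction in one flask).
- No ring is formed: both benzene rings are bought intact (eugenol and 4-bromo-2,6-dimethoxyphenol).

Assumption: the lipase acylates the same enantiotopic CH2OH group as in 2-O-benzylglycerol, giving the (S)-monoester 8; the configuration of 8 is to be confirmed (Mosher esters) before going on.

**Route**

Step 1
Reactants: 1 eugenol (4-allyl-2-methoxyphenol); 2 diethyl chloromalonate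
Product: 3 diethyl 2-(4-allyl-2-methoxyphenoxy)malonate
Conditions: K2CO3 (1.5 equiv), acetone, reflux, 16 h
Reagents that add atoms: none
Why: Williamson-type SN2 O-alkylation of the phenoxide by the doubly activated chloride is a standard entry to 2-aryloxymalonates, forms no stereocentre and leaves the allyl group untouched.

Step 2
Reactants: 3 diethyl 2-(4-allyl-2-methoxyphenoxy)malonate
Product: 6 2-[4-(3-hydroxypropyl)-2-methoxyphenoxy]propane-1,3-diol, via boryl malonate 4 (not isolated), via boryl diol 5 (not isolated)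
Conditions: 9-BBN (1.2 equiv), THF, 0 °C → rt; then LiBH4 (3 equiv), 0 → 40 °C; then 3 M NaOH, 30% H2O2, 0 °C → rt
Reagents that add atoms: hydrogen peroxide, OO
Why: Anti-Markovnikov Brown hydroboration of the terminal alkene by 9-BBN (esters untouched), borohydride reduction of both malonate esters and alkaline peroxide oxidation of the C–B bond run in one flask as an all-boron sequence, giving a mirror-symmetric, prochiral triol with no stereocentre.

Step 3
Reactants: 6 2-[4-(3-hydroxypropyl)-2-methoxyphenoxy]propane-1,3-diol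
Product: 8 3-(4-{[(2S)-1-acetoxy-3-hydroxypropan-2-yl]oxy}-3-methoxyphenyl)propyl acetate, via side-chain monoacetate 7 (not isolated)
Conditions: Burkholderia cepacia lipase (Amano lipase PS, immobilised), vinyl acetate (6 equiv), t-BuOMe, 25 °C, stopped when triacetate starts to appear
Reagents that add atoms: vinyl acetate, CC(=O)OC=C
Why: In this lipase-catalysed irreversible transesterification the remote primary OH is acetylated without stereochemical consequence and the enzyme then acylates one of the two enantiotopic CH2OH groups of the 2-aryloxypropane-1,3-diol unit (enantiotopic-group-selective desymmetrisation, as established for 2-O-benzylglycerol), which sets the single stereocentre as S, while slow over-acylation of the minor enantiomer raises the ee further.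

Step 4
Reactants: 8 3-(4-{[(2S)-1-acetoxy-3-hydroxypropan-2-yl]oxy}-3-methoxyphenyl)propyl acetate
Product: 9 3-(4-{[(2R)-1-acetoxy-3-oxopropan-2-yl]oxy}-3-methoxyphenyl)propyl acetate
Conditions: Dess–Martin periodinane (1.3 equiv), CH2Cl2, 0 °C → rt, 1 h; crude aldehyde used at once
Reagents that add atoms: none
Why: Dess–Martin oxidation of the one free primary alcohol, run promptly under base-free conditions, pre-empts racemising 1,3-acyl migration in 8 and avoids enolisation or loss of the β-acetate, so the stereocentre is kept (S becomes R only through the change in CIP priorities).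

Step 5
Reactants: 9 3-(4-{[(2R)-1-acetoxy-3-oxopropan-2-yl]oxy}-3-methoxyphenyl)propyl acetate; 10 4-bromo-2,6-dimethoxyphenol
Product: 13 (1RS,2R)-1-(4-hydroxy-3,5-dimethoxyphenyl)-2-[4-(3-hydroxypropyl)-2-methoxyphenoxy]propane-1,3-diol, via dilithio phenoxide 11 (not isolated), via diacetate adduct 12 (not isolated)
Conditions: 10 (2.5 equiv), n-BuLi (2.5 equiv), THF, −78 °C; t-BuLi (5.0 equiv), −78 °C, 30 min; then 9, −78 °C, 1 h; then MeOH, K2CO3, −78 °C → rt
Reagents that add atoms: none
Why: Bromine–lithium exchange on the lithium phenoxide gives a C,O-dilithiated aryl nucleophile whose 1,2-addition to the aldehyde is far faster than attack on the acetates, and K2CO3/MeOH transesterification in the same flask removes both acetates; the new carbinol centre forms as an epimer mixture that is irrelevant because it becomes the ketone carbon, while C2 is not touched.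

Step 6
Reactants: 13 (1RS,2R)-1-(4-hydroxy-3,5-dimethoxyphenyl)-2-[4-(3-hydroxypropyl)-2-methoxyphenoxy]propane-1,3-diol
Product: 15 (2R)-3-hydroxy-1-(4-hydroxy-3,5-dimethoxyphenyl)-2-[4-(3-hydroxypropyl)-2-methoxyphenoxy]propan-1-one, via quinone methide 14 (not isolated)
Conditions: DDQ (1.2 equiv), 1,4-dioxane, rt, 2–4 h; filtration, chromatography on silica without base
Reagents that add atoms: none
Why: DDQ dehydrogenation of a p-hydroxybenzylic alcohol removes the benzylic hydride with help of the free para-OH to give the dearomatised hydroxy-quinone methide, whose O-to-O proton shift restores the arene as the aryl ketone, while the primary alcohols, the non-phenolic guaiacyl ring and C2–H are left alone, so the R centre set in step 3 is delivered unchanged.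

**Compound list**

1 | eugenol (4-allyl-2-methoxyphenol) | COc1cc(CC=C)ccc1O | starting material
2 | diethyl chloromalonate | CCOC(=O)C(Cl)C(=O)OCC | starting material
3 | diethyl 2-(4-allyl-2-methoxyphenoxy)malonate | CCOC(=O)C(Oc1ccc(CC=C)cc1OC)C(=O)OCC | intermediate
4 | diethyl 2-{4-[3-(9-borabicyclo[3.3.1]nonan-9-yl)propyl]-2-methoxyphenoxy}malonate (not isolated) | CCOC(=O)C(Oc1ccc(CCCB2C3CCCC2CCC3)cc1OC)C(=O)OCC | intermediate
5 | 2-{4-[3-(9-borabicyclo[3.3.1]nonan-9-yl)propyl]-2-methoxyphenoxy}propane-1,3-diol (not isolated; present as its borate-bound alkoxides) | COc1cc(CCCB2C3CCCC2CCC3)ccc1OC(CO)CO | intermediate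
6 | 2-[4-(3-hydroxypropyl)-2-methoxyphenoxy]propane-1,3-diol (prochiral) | COc1cc(CCCO)ccc1OC(CO)CO | intermediate
7 | 3-{4-[(1,3-dihydroxypropan-2-yl)oxy]-3-methoxyphenyl}propyl acetate (not isolated) | COc1cc(CCCOC(C)=O)ccc1OC(CO)CO | intermediate
8 | 3-(4-{[(2S)-1-acetoxy-3-hydroxypropan-2-yl]oxy}-3-methoxyphenyl)propyl acetate | COc1cc(CCCOC(C)=O)ccc1O[C@H](COC(C)=O)CO | intermediate
9 | 3-(4-{[(2R)-1-acetoxy-3-oxopropan-2-yl]oxy}-3-methoxyphenyl)propyl acetate | COc1cc(CCCOC(C)=O)ccc1O[C@H](COC(C)=O)C=O | intermediate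
10 | 4-bromo-2,6-dimethoxyphenol | COc1cc(Br)cc(OC)c1O | starting material
11 | lithium 4-lithio-2,6-dimethoxyphenoxide (not isolated) | [Li]Oc1c(OC)cc([Li])cc1OC | intermediate
12 | 3-(4-{[(2R,3RS)-1-acetoxy-3-hydroxy-3-(4-hydroxy-3,5-dimethoxyphenyl)propan-2-yl]oxy}-3-methoxyphenyl)propyl acetate (not isolated; dilithium salt in the flask) | COc1cc(CCCOC(C)=O)ccc1O[C@H](COC(C)=O)C(O)c1cc(OC)c(O)c(OC)c1 | intermediate
13 | (1RS,2R)-1-(4-hydroxy-3,5-dimethoxyphenyl)-2-[4-(3-hydroxypropyl)-2-methoxyphenoxy]propane-1,3-diol (C1 epimer mixture) | COc1cc(CCCO)ccc1O[C@H](CO)C(O)c1cc(OC)c(O)c(OC)c1 | intermediate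
14 | 4-{(2R)-1,3-dihydroxy-2-[4-(3-hydroxypropyl)-2-methoxyphenoxy]propylidene}-2,6-dimethoxycyclohexa-2,5-dien-1-one (not isolated) | COc1cc(CCCO)ccc1O[C@H](CO)C(O)=C1C=C(OC)C(=O)C(OC)=C1 | intermediate
15 | (2R)-3-hydroxy-1-(4-hydroxy-3,5-dimethoxyphenyl)-2-[4-(3-hydroxypropyl)-2-methoxyphenoxy]propan-1-one (CNP0283847.2) | COc1cc(CCCO)ccc1O[C@H](CO)C(=O)c1cc(OC)c(O)c(OC)c1 | target

**Step count**

Total: 6 steps. Longest linear sequence: 6 steps (1 → 3 → 6 → 8 → 9 → 13 → 15); 10 is used as bought.

**Steps most likely to fail, with fallbacks**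

Step 3 (desymmetrisation). An aryloxy group in place of benzyloxy may lower the discrimination between the two CH2OH groups or reverse its sense. The third OH complicates monitoring, and 8 can racemise by 1,3-acetyl migration.

Fallback, setting out from 3 and coming back at 13:
- Reduce 3 with LiAlH4 (THF, 0 °C), without hydroboration, to 2-(4-allyl-2-methoxyphenoxy)propane-1,3-diol F1.
- Desymmetrise this simple diol without an enzyme: vinyl benzoate with the dinuclear zinc catalyst made from ZnEt2 and the ProPhenol ligand (2,6-bis{[2-(hydroxydiphenylmethyl)pyrrolidin-1-yl]methyl}-4-methylphenol), toluene, −15 °C. Both ligand enantiomers are available; take the one that gives (2S)-2-(4-allyl-2-methoxyphenoxy)-3-hydroxypropyl benzoate F2. A benzoate also migrates far less readily than an acetate.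
- Oxidise with Dess–Martin periodinane to (2R)-2-(4-allyl-2-methoxyphenoxy)-3-oxopropyl benzoate F3.
- Add 11 as in step 5 to give (2R,3RS)-2-(4-allyl-2-methoxyphenoxy)-3-hydroxy-3-(4-hydroxy-3,5-dimethoxyphenyl)propyl benzoate F4, and cleave the benzoate in the same flask with K2CO3/MeOH to (1RS,2R)-2-(4-allyl-2-methoxyphenoxy)-1-(4-hydroxy-3,5-dimethoxyphenyl)propane-1,3-diol F5.
- Hydroborate with excess 9-BBN (THF, rt → 50 °C) to (1RS,2R)-2-{4-[3-(9-borabicyclo[3.3.1]nonan-9-yl)propyl]-2-methoxyphenoxy}-1-(4-hydroxy-3,5-dimethoxyphenyl)propane-1,3-diol F6, and oxidise with H2O2/aqueous NaOAc to reach 13.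

Step 5 (aryl addition). The dilithiated phenoxide 11 is poorly soluble and basic. Aldehyde 9 can enolise, which erodes ee, or lose acetate by β-elimination.

Fallback, setting out from 10 (with 9) and coming back at 13:
- Mask the phenol with tert-butyldimethylsilyl chloride and imidazole in DMF to give (4-bromo-2,6-dimethoxyphenoxy)(tert-butyl)dimethylsilane F7.
- Exchange with n-BuLi (1.05 equiv, THF, −78 °C) to the soluble mono-lithiated reagent [4-(tert-butyldimethylsilyloxy)-3,5-dimethoxyphenyl]lithium F8, which can be used in near-stoichiometric amount.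
- Add it to 9 at −78 °C to give 3-(4-{[(2R,3RS)-1-acetoxy-3-[4-(tert-butyldimethylsilyloxy)-3,5-dimethoxyphenyl]-3-hydroxypropan-2-yl]oxy}-3-methoxyphenyl)propyl acetate F9.
- K2CO3 in MeOH at 40 °C removes both acetates and the aryl silyl ether in one operation and gives 13.

Step 6 (DDQ oxidation). Possible problems are over-oxidation, loss of the side chain to 2,6-dimethoxybenzoquinone, and enolisation of the product on work-up. The ee of 15 should be checked by chiral HPLC.

Fallback, setting out from 13 and coming back at 15: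
- Silylate the two primary alcohols and the phenol selectively with tert-butyldimethylsilyl chloride (3.3 equiv) and imidazole in DMF at 0 °C. The hindered secondary benzylic OH stays free, giving (1RS,2R)-3-(tert-butyldimethylsilyloxy)-1-[4-(tert-butyldimethylsilyloxy)-3,5-dimethoxyphenyl]-2-{4-[3-(tert-butyldimethylsilyloxy)propyl]-2-methoxyphenoxy}propan-1-ol F10.
- Oxidise the remaining alcohol with Dess–Martin periodinane to (2R)-3-(tert-butyldimethylsilyloxy)-1-[4-(tert-butyldimethylsilyloxy)-3,5-dimethoxyphenyl]-2-{4-[3-(tert-butyldimethylsilyloxy)propyl]-2-methoxyphenoxy}propan-1-one F11.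
- Remove the three silyl groups under acidic, non-enolising conditions (HF·pyridine, THF, 0 °C → rt) to give 15.

**Further compounds**

F1 | step 3 | 2-(4-allyl-2-methoxyphenoxy)propane-1,3-diol | COc1cc(CC=C)ccc1OC(CO)CO
F2 | step 3 | (2S)-2-(4-allyl-2-methoxyphenoxy)-3-hydroxypropyl benzoate | COc1cc(CC=C)ccc1O[C@H](COC(=O)c1ccccc1)CO
F3 | step 3 | (2R)-2-(4-allyl-2-methoxyphenoxy)-3-oxopropyl benzoate | COc1cc(CC=C)ccc1O[C@H](COC(=O)c1ccccc1)C=O
F4 | step 3 | (2R,3RS)-2-(4-allyl-2-methoxyphenoxy)-3-hydroxy-3-(4-hydroxy-3,5-dimethoxyphenyl)propyl benzoate | COc1cc(CC=C)ccc1O[C@H](COC(=O)c1ccccc1)C(O)c1cc(OC)c(O)c(OC)c1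
F5 | step 3 | (1RS,2R)-2-(4-allyl-2-methoxyphenoxy)-1-(4-hydroxy-3,5-dimethoxyphenyl)propane-1,3-diol | COc1cc(CC=C)ccc1O[C@H](CO)C(O)c1cc(OC)c(O)c(OC)c1
F6 | step 3 | (1RS,2R)-2-{4-[3-(9-borabicyclo[3.3.1]nonan-9-yl)propyl]-2-methoxyphenoxy}-1-(4-hydroxy-3,5-dimethoxyphenyl)propane-1,3-diol | COc1cc(CCCB2C3CCCC2CCC3)ccc1O[C@H](CO)C(O)c1cc(OC)c(O)c(OC)c1
F7 | step 5 | (4-bromo-2,6-dimethoxyphenoxy)(tert-butyl)dimethylsilane | COc1cc(Br)cc(OC)c1O[Si](C)(C)C(C)(C)C
F8 | step 5 | [4-(tert-butyldimethylsilyloxy)-3,5-dimethoxyphenyl]lithium | [Li]c1cc(OC)c(O[Si](C)(C)C(C)(C)C)c(OC)c1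
F9 | step 5 | 3-(4-{[(2R,3RS)-1-acetoxy-3-[4-(tert-butyldimethylsilyloxy)-3,5-dimethoxyphenyl]-3-hydroxypropan-2-yl]oxy}-3-methoxyphenyl)propyl acetate | COc1cc(CCCOC(C)=O)ccc1O[C@H](COC(C)=O)C(O)c1cc(OC)c(O[Si](C)(C)C(C)(C)C)c(OC)c1
F10 | step 6 | (1RS,2R)-3-(tert-butyldimethylsilyloxy)-1-[4-(tert-butyldimethylsilyloxy)-3,5-dimethoxyphenyl]-2-{4-[3-(tert-butyldimethylsilyloxy)propyl]-2-methoxyphenoxy}propan-1-ol | COc1cc(CCCO[Si](C)(C)C(C)(C)C)ccc1O[C@H](CO[Si](C)(C)C(C)(C)C)C(O)c1cc(OC)c(O[Si](C)(C)C(C)(C)C)c(OC)c1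
F11 | step 6 | (2R)-3-(tert-butyldimethylsilyloxy)-1-[4-(tert-butyldimethylsilyloxy)-3,5-dimethoxyphenyl]-2-{4-[3-(tert-butyldimethylsilyloxy)propyl]-2-methoxyphenoxy}propan-1-one | COc1cc(CCCO[Si](C)(C)C(C)(C)C)ccc1O[C@H](CO[Si](C)(C)C(C)(C)C)C(=O)c1cc(OC)c(O[Si](C)(C)C(C)(C)C)c(OC)c1
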